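Its constants come from no measurement; the run is a simulation.

**The vessel.** A closed, stirred vessel holds solid Za, which feeds dissolved Zb; Zb meets Zc to give Ze, while Zd takes some Za to Zf.

    Za ⇌ Zb, rate k1*(cs1 - [Zb]) while solid is left; crystals form when [Zb] > cs1 (cs1 = 29 mM, k1 = 0.179 s⁻¹)
    Za + Zd → Zf (k2 = 1.93 M⁻¹ s⁻¹)
    Zb + Zc → Ze (k3 = 0.437 M⁻¹ s⁻¹)

Za 0.054 M; Zc 1.00 equiv; Zd 2.70 mM; time 4.0 min

- solid, in amounts per volume of the solution: Za
- at the start none of Za is in solution
- run time (flask): 4.0 min

- dawn: doubling the amount of Zc, all else as stated
- dusk: doubling the dissolution coefficient of step 1, all else as stated
- summer: doubling the solubility in step 1, all else as stated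

- how much Ze there is at 4.0 min, in percent of the Za charged
- the change that raises the amount of Ze at 4.0 min, in percent of the Za charged most ("none" if none brings more than 2 percentage points) (dawn / dusk / summer / none)
- amount of Ze at 4.0 min, in percent of the Za charged, after dusk

**Reaction count.** Zb and Zc enter in equal amounts, so their coupling is a second-order reaction of equal partners. Divide its rate at full charge, rate constant times charge squared, by the mean rate that would spend the charge within the run, charge over time. The quotient, rate constant times charge times time, is 5.66: the reaction count, the number of second-order time scales in the run. Equal partners then convert the count over one plus the count, here 85.0%.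

**One number enough?** Not quite. Dissolving outruns the coupling, by a ratio of 7.59, so dusk should add little. But dissolved Zb stops at 29 mM, 53.7% of the charge, so the early rate stays below what the count assumes. Zd can also take up to 5.00% of the Za. This reckoning commits to about 80.0%, and to dawn.

**The forecast.** It gives 81%, dawn as the best change and 81.6% after dusk, holding that “the near-equimolar Zb and Zc finish by slow second-order reaction”.

**The result.** The flask gives 81.7% and 82.2% after dusk. The change dawn gains the most, 15 percentage points, against 2.2 points for summer and 0.5 points for dusk.

**Falling Zc.** A count of 5.66 describes a flask whose Ze is held back by the falling level of Zc, together with the reading being taken at that time and not ten times later. With Zc held at its charge, this flask reaches 95.5%. The forecast's 81% would stand wrong if the charge of Zc changed: at 0.901 equiv or 1.13 equiv the answer in this flask has moved by 5 points. The neighbour flask, with 0.022 M of Za, has a count of 2.31, which reckons to 69.8%, and it stands at 68.8%.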